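The numbers in the tables were generated by integration from invented constants; the scatter is artificial.

Late on, Sunday's run stands still. Counting target once and over-reaction product twice, it holds 102% of the substrate charged at 4.00 h, about what the partner charge amounts to. So over-reaction product looks like target that has taken a second partner, formed after target. Early on, its ratio to target should therefore rise from zero, at a pace proportional to [partner]: while [partner] stays near its charge, target is used up pseudo-first-order.

all flasks: substrate 0.050 M; second catalyst 0.32 mM
- Tuesday's: partner 0.050 M; free catalyst 0.55 mM; the very flask that is asked about, followed so far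
- Sunday's: partner 0.050 M; free catalyst 0.83 mM; run made earlier
- flask: partner 0.0500 M; free catalyst 0.55 mM; time 12 h

- Tuesday's (time / h: over-reaction product / %, target / %, substrate / %): 0.333: 12.3, 21.0, 8.6; 0.833: 28.4, 25.1, 0; 1.50: 35.6, 26.6, 0; 2.50: 37.8, 25.4, 0.2
- Sunday's (time / h: over-reaction product / %, target / %, substrate / %): 2.00: 35.9, 26.9, 0; 4.00: 37.2, 27.1, 0; 6.00: 37.3, 26.3, 0; 8.00: 36.9, 26.1, 0.1

(each reading ± 0.5 percentage points)

- ratio of over-reaction product to target at 4.0 min
- ratio of over-reaction product to target at 12 h



The early ratio is then a contest of two times, the time elapsed and a second one read from the first reading of Tuesday's flask. Dividing 0.333 h by the ratio there gives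

34.1 min

This is the ratio clock, the time in which the ratio would reach one on a straight rise from zero. It is a rough clock, for by the same count 45.6% of the partner charge is already used at 0.333 h. My reckoning for 4.0 min is therefore

ratio = 4.0 min / 34.1 min = 0.117

The forecast gives 0.2 (0.08 to 0.4), higher than this reckoning. For 12 h it gives 1.4 (1.3 to 1.52), on the ground that “Tuesday's flask should reach the same plateau”.

Tuesday's flask gives 0.109 at 4.0 min and 1.45 at 12 h.

    substrate + free catalyst → free catalyst + intermediate (k = 223 L mol⁻¹ min⁻¹)
    partner + second catalyst + intermediate → second catalyst + target (k = 2880 L² mol⁻² min⁻¹)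
    partner + target → over-reaction product (k = 1.53 L mol⁻¹ min⁻¹)

The ratio in Tuesday's flask reaches one at 40.8 min, later than the ratio clock of 34.1 min. For a neighbouring flask charged with 0.12 M of partner, the clock shortened in proportion comes to 14.2 min, so 4.0 min on that clock gives 0.282; that flask gives 0.277.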